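**Retrosynthetic overview**

1. Numbering used below: ring A = C1–C5 and C10 (C4 carries the gem-dimethyl group); ring B = C5–C10 (C5=C10 alkene, C8 = CHMe, C9 = quaternary centre); C11 = benzylic CH2.
2. Quinone ring ⇐ oxidative demethylation and selective hydrolysis of a 2,3,5,6-tetramethoxyphenyl group; C9–CH3 ⇐ C9–CO2H; C9–C11 ⇐ benzylation of the C9 enediolate anti to the C8 methyl; C8 stereocentre ⇐ asymmetric hydrogenation of C8=C9.
3. Ring B ⇐ [4+2] cycloaddition of ethylene across C5 and C8 of a ring-A-fused 2-pyranone-4-carboxylic acid (new bonds C5–C6 and C7–C8), then loss of CO2. This one operation builds ring B, places the tetrasubstituted C5=C10 alkene regiospecifically and leaves C8=C9 as an acrylic acid ready to receive both stereocentres.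
4. Enabling feature: the temporary 2-pyranone ring, whose O–C(=O) bridge between C5 and C8 locks the diene C5=C10–C9=C8 s-cis and is expelled after the cycloaddition; the pyranone comes from 2,2-dimethylcyclohexanone, methylmalonyl dichloride and CO.
5. Ring order: ring A (bought) → temporary pyranone ring → ring B (key step) → quinone ring unveiled last from the attached arene.

Key step: step 5

Remark: methylmalonyl dichloride is taken as purchasable (otherwise one operation from methylmalonic acid), and the hand of the BINAP complex that gives the 8S series is to be established on the first run.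

**Route**

Step 1
Reactants: 1 2,2-dimethylcyclohexanone
Product: 2 trimethyl[(6,6-dimethylcyclohex-1-en-1-yl)oxy]silane
Conditions: TMSOTf, Et3N, CH2Cl2, 0 °C
Reagents that add atoms: trimethylsilyl trifluoromethanesulfonate, C[Si](C)(C)OS(=O)(=O)C(F)(F)F
Why: Soft enolisation and O-silylation (silyl enol ether formation) can only occur toward the single enolisable CH2 of 1, which fixes the regiochemistry of the later pyranone.

Step 2
Reactants: 2 trimethyl[(6,6-dimethylcyclohex-1-en-1-yl)oxy]silane; 3 methylmalonyl dichloride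
Product: 5 4-hydroxy-3,8,8-trimethyl-5,6,7,8-tetrahydro-2H-chromen-2-one, via keto acid chloride 4 (not isolated)
Conditions: Et2O, −20 °C → rt
Reagents that add atoms: none
Why: C-acylation of the silyl enol ether by one acid chloride followed by enol lactonisation onto the second is the established route from silyl enol ethers and malonyl dichlorides to 4-hydroxy-2-pyranones, and it builds the temporary ring with the future C8 methyl already in place.

Step 3
Reactants: 5 4-hydroxy-3,8,8-trimethyl-5,6,7,8-tetrahydro-2H-chromen-2-one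
Product: 6 3,8,8-trimethyl-2-oxo-5,6,7,8-tetrahydro-2H-chromen-4-yl trifluoromethanesulfonate
Conditions: Tf2O, Et3N, CH2Cl2, −78 → 0 °C
Reagents that add atoms: trifluoromethanesulfonic anhydride, O=S(=O)(OS(=O)(=O)C(F)(F)F)C(F)(F)F
Why: The acidic vinylogous-acid OH of a 4-hydroxypyranone should be O-sulfonylated cleanly to a vinyl triflate of the kind routinely used in couplings of pyranones and coumarins.

Step 4
Reactants: 6 3,8,8-trimethyl-2-oxo-5,6,7,8-tetrahydro-2H-chromen-4-yl trifluoromethanesulfonate
Product: 8 3,8,8-trimethyl-2-oxo-5,6,7,8-tetrahydro-2H-chromene-4-carboxylic acid, via mixed acetic anhydride 7 (not isolated)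
Conditions: Pd(OAc)2 (5 mol %), dppf, CO (1 atm), KOAc, DMF, 60 °C; then dilute aq. HCl
Reagents that add atoms: carbon monoxide, [C-]#[O+]; potassium acetate, CC(=O)[O-].[K+] (acetyl group in 7 only); water, O
Why: Palladium-catalysed hydroxycarbonylation of a vinyl triflate (oxidative addition, CO insertion, acetate capture to 7, hydrolysis on work-up) installs the C9 carboxyl group under non-hydrolytic conditions that spare the lactone.

Step 5
Reactants: 8 3,8,8-trimethyl-2-oxo-5,6,7,8-tetrahydro-2H-chromene-4-carboxylic acid; 9 ethylene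
Product: 11 2,5,5-trimethyl-3,4,5,6,7,8-hexahydronaphthalene-1-carboxylic acid, via bridged bicyclic lactone 10 (not isolated)
Conditions: ethylene (60 bar), toluene, BHT (cat.), 180 °C, autoclave
Reagents that add atoms: none
Why: Ethylene adds suprafacially across C8 and C5 (C3 and C8a of the pyranone), the termini of the diene that the lactone ring holds s-cis, to give the 2-oxabicyclo[2.2.2]octenone 10, which at this temperature loses CO2 by retro-[4+2] so that the new sigma bonds C5–C6 and C7–C8 remain and the diene reappears as C5=C10/C8=C9. The closest known reaction type is the Diels–Alder/decarboxylation of 2-pyranones (coumalates and alkylpyranones) with ethylene and other simple alkenes to give cyclohexa-1,3-dienes. Ring B is closed by an intermolecular [4+2] cycloaddition in which both bonds form in one concerted event on one face of the planar pyranone, and the temporary oxygen-bridged ring is opened again by the cycloreversion. No stereocentre survives, because the two bridgehead centres of 10 are erased with the CO2 loss, so facial and endo/exo selectivity are irrelevant, and regiochemistry does not arise with symmetric ethylene. The step needs mono-addition without aromatisation or double-bond migration: the product diene has two fully substituted termini and should be a far poorer diene than 8, no oxidant is present, and [1,5]-hydrogen shifts in cyclohexa-1,3-dienes are slow at 180 °C. The C9 carboxyl group lowers the LUMO of the pyranone toward the unactivated alkene and is carried on as the handle for both stereocentres.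

Step 6
Reactants: 11 2,5,5-trimethyl-3,4,5,6,7,8-hexahydronaphthalene-1-carboxylic acid
Product: 12 (1S,2S)-2,5,5-trimethyl-1,2,3,4,5,6,7,8-octahydronaphthalene-1-carboxylic acid
Conditions: Ru(OAc)2(BINAP) (2 mol %, enantiomer chosen to give 12), H2 (50 bar), Et3N (1 equiv), MeOH, 40 °C
Reagents that add atoms: none
Why: Carboxylate-directed asymmetric hydrogenation of a tetrasubstituted α,β-unsaturated acid by a ruthenium–BINAP dicarboxylate should add H2 only to the C8=C9 bond held at the metal by the carboxylate, with the ligand choosing the face and so setting C8 as S, while the unactivated tetrasubstituted C5=C10 bond is left alone and the C9 configuration does not matter because step 9 erases it.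

Step 7
Reactants: 13 1,2,4,5-tetramethoxybenzene
Product: 15 (2,3,5,6-tetramethoxyphenyl)methanol, via aryllithium 14 (not isolated)
Conditions: n-BuLi, THF, 0 °C → rt; then (CH2O)n, 0 °C → rt; aq. NH4Cl
Reagents that add atoms: n-butyllithium, [Li]CCCC (lithium in 14 only); formaldehyde from paraformaldehyde, C=O
Why: Directed ortho-lithiation between two methoxy groups (the two free positions are equivalent) followed by hydroxymethylation of the aryllithium with formaldehyde should give the benzylic alcohol.

Step 8
Reactants: 15 (2,3,5,6-tetramethoxyphenyl)methanol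
Product: 16 3-(bromomethyl)-1,2,4,5-tetramethoxybenzene
Conditions: PBr3, Et2O, 0 °C; used at once
Reagents that add atoms: phosphorus tribromide, BrP(Br)Br
Why: PBr3 converts the electron-rich benzylic alcohol into the bromide by nucleophilic substitution under non-oxidising conditions that the tetramethoxyarene tolerates.

Step 9
Reactants: 12 (1S,2S)-2,5,5-trimethyl-1,2,3,4,5,6,7,8-octahydronaphthalene-1-carboxylic acid; 16 3-(bromomethyl)-1,2,4,5-tetramethoxybenzene
Product: 18 (1S,2S)-2,5,5-trimethyl-1-[(2,3,5,6-tetramethoxyphenyl)methyl]-1,2,3,4,5,6,7,8-octahydronaphthalene-1-carboxylic acid, via dilithium enediolate 17 (not isolated)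
Conditions: LiN(i-Pr)2 (2.2 equiv), THF–DMPU, −78 → 0 °C; then 16, −78 °C → rt; dilute aq. HCl
Reagents that add atoms: lithium diisopropylamide, [Li]N(C(C)C)C(C)C (lithium in 17 only)
Why: Double deprotonation gives enediolate 17, which should be alkylated at C9 (alpha-selective alkylation of a carboxylic acid dienediolate by a reactive benzylic halide) on the face anti to the C8 methyl group, which A(1,3) strain with the exocyclic enediolate forces pseudoaxial, so that the benzyl group ends up trans and the carboxyl group cis to that methyl while the C5=C10 bond stays where the cycloreversion placed it.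

Step 10
Reactants: 18 (1S,2S)-2,5,5-trimethyl-1-[(2,3,5,6-tetramethoxyphenyl)methyl]-1,2,3,4,5,6,7,8-octahydronaphthalene-1-carboxylic acid
Product: 19 {(1S,2S)-2,5,5-trimethyl-1-[(2,3,5,6-tetramethoxyphenyl)methyl]-1,2,3,4,5,6,7,8-octahydronaphthalen-1-yl}methanol
Conditions: LiAlH4, THF, reflux
Reagents that add atoms: none
Why: LiAlH4 reduces even a quaternary, neopentyl-type carboxylic acid to the primary alcohol without touching the tetrasubstituted alkene or the aryl ethers.

Step 11
Reactants: 19 {(1S,2S)-2,5,5-trimethyl-1-[(2,3,5,6-tetramethoxyphenyl)methyl]-1,2,3,4,5,6,7,8-octahydronaphthalen-1-yl}methanol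
Product: 20 (1S,2S)-2,5,5-trimethyl-1-[(2,3,5,6-tetramethoxyphenyl)methyl]-1,2,3,4,5,6,7,8-octahydronaphthalene-1-carbaldehyde
Conditions: Dess–Martin periodinane, NaHCO3, CH2Cl2, rt
Reagents that add atoms: none
Why: Dess–Martin oxidation should give the non-enolisable neopentyl aldehyde under neutral buffered conditions that leave the electron-rich arene alone.

Step 12
Reactants: 20 (1S,2S)-2,5,5-trimethyl-1-[(2,3,5,6-tetramethoxyphenyl)methyl]-1,2,3,4,5,6,7,8-octahydronaphthalene-1-carbaldehyde
Product: 22 3-{[(1R,2S)-1,2,5,5-tetramethyl-1,2,3,4,5,6,7,8-octahydronaphthalen-1-yl]methyl}-1,2,4,5-tetramethoxybenzene, via hydrazone 21 (not isolated)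
Conditions: N2H4·H2O, KOH, diethylene glycol, 130 → 200 °C
Reagents that add atoms: hydrazine, NN (nitrogen in 21 only)
Why: Wolff–Kishner reduction in the Huang-Minlon procedure should turn the hindered non-enolisable aldehyde into the C9 methyl group through hydrazone 21, with no epimerisable centre and no acid present (the change of descriptor at C9 from S to R is only a change of CIP priorities).

Step 13
Reactants: 22 3-{[(1R,2S)-1,2,5,5-tetramethyl-1,2,3,4,5,6,7,8-octahydronaphthalen-1-yl]methyl}-1,2,4,5-tetramethoxybenzene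
Product: 23 2,5-dimethoxy-3-{[(1R,2S)-1,2,5,5-tetramethyl-1,2,3,4,5,6,7,8-octahydronaphthalen-1-yl]methyl}cyclohexa-2,5-diene-1,4-dione
Conditions: (NH4)2Ce(NO3)6, MeCN–H2O, 0 °C
Reagents that add atoms: water, O
Why: Oxidative demethylation of a 1,4-dimethoxyarene by (NH4)2Ce(NO3)6 gives the p-quinone, either para pair of the symmetric tetramethoxy ring leads to the same 2,5-dimethoxyquinone, and the arene is far more easily oxidised than the tetrasubstituted alkene.

Step 14
Reactants: 23 2,5-dimethoxy-3-{[(1R,2S)-1,2,5,5-tetramethyl-1,2,3,4,5,6,7,8-octahydronaphthalen-1-yl]methyl}cyclohexa-2,5-diene-1,4-dione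
Product: 24 2-hydroxy-5-methoxy-3-{[(1R,2S)-1,2,5,5-tetramethyl-1,2,3,4,5,6,7,8-octahydronaphthalen-1-yl]methyl}cyclohexa-2,5-diene-1,4-dione
Conditions: KOH, MeOH–H2O, rt; then dilute HCl, 0 °C, brief
Reagents that add atoms: potassium hydroxide, [K+].[OH-]
Why: Hydroxide should exchange the vinylogous-ester methoxy group next to the alkyl chain by addition–elimination, a selectivity established for 2,5-dimethoxy-3-alkyl-1,4-benzoquinones, and the product stays as its stable anion until a short cold acidification that avoids acid-mediated cyclisation onto C5=C10.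

**Compound list**

1 | 2,2-dimethylcyclohexanone | CC1(C)CCCCC1=O | starting material
2 | trimethyl[(6,6-dimethylcyclohex-1-en-1-yl)oxy]silane | C[Si](C)(C)OC1=CCCCC1(C)C | intermediate
3 | methylmalonyl dichloride (2-methylpropanedioyl dichloride) | CC(C(Cl)=O)C(Cl)=O | starting material
4 | 3-(3,3-dimethyl-2-oxocyclohexyl)-2-methyl-3-oxopropanoyl chloride (not isolated) | CC(C(Cl)=O)C(=O)C1CCCC(C)(C)C1=O | intermediate
5 | 4-hydroxy-3,8,8-trimethyl-5,6,7,8-tetrahydro-2H-chromen-2-one | CC1=C(O)C2=C(OC1=O)C(C)(C)CCC2 | intermediate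
6 | 3,8,8-trimethyl-2-oxo-5,6,7,8-tetrahydro-2H-chromen-4-yl trifluoromethanesulfonate | CC1=C(OS(=O)(=O)C(F)(F)F)C2=C(OC1=O)C(C)(C)CCC2 | intermediate
7 | acetic 3,8,8-trimethyl-2-oxo-5,6,7,8-tetrahydro-2H-chromene-4-carboxylic anhydride (not isolated) | CC(=O)OC(=O)C1=C(C)C(=O)OC2=C1CCCC2(C)C | intermediate
8 | 3,8,8-trimethyl-2-oxo-5,6,7,8-tetrahydro-2H-chromene-4-carboxylic acid | CC1=C(C(=O)O)C2=C(OC1=O)C(C)(C)CCC2 | intermediate
9 | ethylene | C=C | starting material
10 | bridged lactone from 8 and ethylene: 2-oxabicyclo[2.2.2]oct-5-en-3-one with ring A fused at the oxygen-bearing bridgehead and the adjacent alkene carbon, methyl on the other bridgehead, CO2H on the second alkene carbon (racemic, not isolated) | CC12CCC3(OC1=O)C(C)(C)CCCC3=C2C(=O)O | intermediate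
11 | 2,5,5-trimethyl-3,4,5,6,7,8-hexahydronaphthalene-1-carboxylic acid | CC1=C(C(=O)O)C2=C(CC1)C(C)(C)CCC2 | intermediate
12 | (1S,2S)-2,5,5-trimethyl-1,2,3,4,5,6,7,8-octahydronaphthalene-1-carboxylic acid | OC(=O)[C@@H]1C2=C(CC[C@@H]1C)C(C)(C)CCC2 | intermediate
13 | 1,2,4,5-tetramethoxybenzene | COc1cc(OC)c(OC)cc1OC | starting material
14 | (2,3,5,6-tetramethoxyphenyl)lithium (not isolated) | [Li]c1c(OC)c(OC)cc(OC)c1OC | intermediate
15 | (2,3,5,6-tetramethoxyphenyl)methanol | COc1cc(OC)c(OC)c(CO)c1OC | intermediate
16 | 3-(bromomethyl)-1,2,4,5-tetramethoxybenzene | COc1cc(OC)c(OC)c(CBr)c1OC | intermediate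
17 | dilithium enediolate of 12, C8 still S (not isolated) | [Li]OC(O[Li])=C1C2=C(CC[C@@H]1C)C(C)(C)CCC2 | intermediate
18 | (1S,2S)-2,5,5-trimethyl-1-[(2,3,5,6-tetramethoxyphenyl)methyl]-1,2,3,4,5,6,7,8-octahydronaphthalene-1-carboxylic acid | OC(=O)[C@]1(Cc2c(OC)c(OC)cc(OC)c2OC)C2=C(CC[C@@H]1C)C(C)(C)CCC2 | intermediate
19 | {(1S,2S)-2,5,5-trimethyl-1-[(2,3,5,6-tetramethoxyphenyl)methyl]-1,2,3,4,5,6,7,8-octahydronaphthalen-1-yl}methanol | OC[C@]1(Cc2c(OC)c(OC)cc(OC)c2OC)C2=C(CC[C@@H]1C)C(C)(C)CCC2 | intermediate
20 | (1S,2S)-2,5,5-trimethyl-1-[(2,3,5,6-tetramethoxyphenyl)methyl]-1,2,3,4,5,6,7,8-octahydronaphthalene-1-carbaldehyde | O=C[C@]1(Cc2c(OC)c(OC)cc(OC)c2OC)C2=C(CC[C@@H]1C)C(C)(C)CCC2 | intermediate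
21 | hydrazone of 20 (not isolated) | NN=C[C@]1(Cc2c(OC)c(OC)cc(OC)c2OC)C2=C(CC[C@@H]1C)C(C)(C)CCC2 | intermediate
22 | 3-{[(1R,2S)-1,2,5,5-tetramethyl-1,2,3,4,5,6,7,8-octahydronaphthalen-1-yl]methyl}-1,2,4,5-tetramethoxybenzene | COc1cc(OC)c(OC)c(C[C@@]2(C)C3=C(CC[C@@H]2C)C(C)(C)CCC3)c1OC | intermediate
23 | 2,5-dimethoxy-3-{[(1R,2S)-1,2,5,5-tetramethyl-1,2,3,4,5,6,7,8-octahydronaphthalen-1-yl]methyl}cyclohexa-2,5-diene-1,4-dione | COC1=CC(=O)C(OC)=C(C[C@@]2(C)C3=C(CC[C@@H]2C)C(C)(C)CCC3)C1=O | intermediate
24 | 2-hydroxy-5-methoxy-3-{[(1R,2S)-1,2,5,5-tetramethyl-1,2,3,4,5,6,7,8-octahydronaphthalen-1-yl]methyl}cyclohexa-2,5-diene-1,4-dione | COC1=CC(=O)C(O)=C(C[C@@]2(C)C3=C(CC[C@@H]2C)C(C)(C)CCC3)C1=O | target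

**Step count and risks**

Total steps: 14. Longest linear sequence: 12 (steps 1–6 and 9–14); steps 7–8 make the benzylic bromide for the convergent step 9.

Most likely to fail, step 5. The cycloaddition may be too slow at the two fully substituted diene termini (C5 sits next to the quaternary C4), so that thermal decarboxylation or oligomerisation of the pyranone takes over. The fallback brings the two-carbon unit in at the alkyne oxidation level and then restores the diene. Acid 8 is heated with phenyl vinyl sulfoxide (toluene, 140 °C), an electron-poor acetylene equivalent matched to the alkyl-rich pyranone. The sulfinyl bridged lactone F1 (not isolated; either regioisomer serves, sulfur at C7 drawn) loses CO2 to the sulfinyl cyclohexadiene F2 (not isolated), which eliminates benzenesulfenic acid to the aromatic acid 2,5,5-trimethyl-5,6,7,8-tetrahydronaphthalene-1-carboxylic acid F3. Birch reduction (Li, NH3, THF, t-BuOH, −78 °C, then NH4Cl) should give 2,5,5-trimethyl-1,4,5,6,7,8-hexahydronaphthalene-1-carboxylic acid F4, with C5=C10 and C7=C8. Base-mediated conjugation (KOt-Bu, DMSO, rt) is expected to move C7=C8 to C8=C9, the fully substituted conjugated position, and return to 11.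

Second, step 6. Hydrogen may add 1,4 across the homoannular diene, the C5=C10 bond may migrate at the metal hydride, or facial discrimination at the tetrasubstituted alkene may be insufficient. The fallback gives up catalytic control and resolves. From 11, dissolving-metal reduction (Li, NH3–THF, −78 °C, excess metal destroyed with isoprene) and trapping of the resulting enediolate with bromide 16 should give the racemic trans acid F5, the racemate of 18, with the same anti alkylation. Salt formation with 1-phenylethylamine and fractional crystallisation would give the 1-phenylethylammonium salt F6 of the (1S,2S) acid (using the amine enantiomer that makes this salt the less soluble one), and acidification returns to 18.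

Third, step 9. C-alkylation at the fully substituted C9 may lose to O-alkylation, to attack at the gamma position C5, or to decomposition of the very electron-rich benzylic bromide before it is captured. The fallback replaces the alkylation by an aldol addition and a benzylic deoxygenation. From 12, esterification (TMSCHN2, MeOH–toluene) gives methyl (1S,2S)-2,5,5-trimethyl-1,2,3,4,5,6,7,8-octahydronaphthalene-1-carboxylate F7. Alcohol 15 is oxidised (MnO2, CH2Cl2) to 2,3,5,6-tetramethoxybenzaldehyde F8. Deprotonation of F7 with LiN(i-Pr)2 (THF, −78 °C) gives the lithium ester enolate F9 (not isolated), which should add to F8 anti to the C8 methyl to give the β-hydroxy ester F10 (carbinol configuration irrelevant). Ionic deoxygenation of the electron-rich benzylic alcohol (Et3SiH, BF3·OEt2, CH2Cl2, −78 °C) gives the methyl ester F11 of 18, and LiAlH4 reduction returns to 19.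

**Further compounds**

F1 | step 5 | sulfinyl bridged lactone from 8 and phenyl vinyl sulfoxide (sulfur at C7, not isolated) | CC12C(S(=O)c4ccccc4)CC3(OC1=O)C(C)(C)CCCC3=C2C(=O)O
F2 | step 5 | 2,5,5-trimethyl-3-(phenylsulfinyl)-3,4,5,6,7,8-hexahydronaphthalene-1-carboxylic acid (not isolated) | CC1=C(C(=O)O)C2=C(CC1S(=O)c1ccccc1)C(C)(C)CCC2
F3 | step 5 | 2,5,5-trimethyl-5,6,7,8-tetrahydronaphthalene-1-carboxylic acid | Cc1ccc2c(c1C(=O)O)CCCC2(C)C
F4 | step 5 | 2,5,5-trimethyl-1,4,5,6,7,8-hexahydronaphthalene-1-carboxylic acid (racemic) | CC1=CCC2=C(C1C(=O)O)CCCC2(C)C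
F5 | step 6 | racemic trans acid, racemate of 18 | OC(=O)[C@]1(Cc2c(OC)c(OC)cc(OC)c2OC)C2=C(CC[C@@H]1C)C(C)(C)CCC2.OC(=O)[C@@]1(Cc2c(OC)c(OC)cc(OC)c2OC)C2=C(CC[C@H]1C)C(C)(C)CCC2
F6 | step 6 | 1-phenylethylammonium salt of 18 (hand of the amine not drawn) | CC([NH3+])c1ccccc1.[O-]C(=O)[C@]1(Cc2c(OC)c(OC)cc(OC)c2OC)C2=C(CC[C@@H]1C)C(C)(C)CCC2
F7 | step 9 | methyl (1S,2S)-2,5,5-trimethyl-1,2,3,4,5,6,7,8-octahydronaphthalene-1-carboxylate | COC(=O)[C@@H]1C2=C(CC[C@@H]1C)C(C)(C)CCC2
F8 | step 9 | 2,3,5,6-tetramethoxybenzaldehyde | COc1cc(OC)c(OC)c(C=O)c1OC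
F9 | step 9 | lithium ester enolate of F7 (not isolated) | COC(O[Li])=C1C2=C(CC[C@@H]1C)C(C)(C)CCC2
F10 | step 9 | methyl (1S,2S)-1-[hydroxy(2,3,5,6-tetramethoxyphenyl)methyl]-2,5,5-trimethyl-1,2,3,4,5,6,7,8-octahydronaphthalene-1-carboxylate (carbinol epimers) | COC(=O)[C@]1(C(O)c2c(OC)c(OC)cc(OC)c2OC)C2=C(CC[C@@H]1C)C(C)(C)CCC2
F11 | step 9 | methyl (1S,2S)-2,5,5-trimethyl-1-[(2,3,5,6-tetramethoxyphenyl)methyl]-1,2,3,4,5,6,7,8-octahydronaphthalene-1-carboxylate | COC(=O)[C@]1(Cc2c(OC)c(OC)cc(OC)c2OC)C2=C(CC[C@@H]1C)C(C)(C)CCC2
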